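**Plan**

1. Numbering: C7 is the lactone carbinol bearing the pyrogallol ring, C8 the β ring-fusion carbon, and C9 the ether CH2. C7' is the ether carbinol bearing the catechol ring, C8' the α ring-fusion carbon, and C9' the lactone C=O. "Exo" means on the convex face of the bicycle, cis to H8 and H8'.
2. Enabling feature: in the tetrahydrofuran ring the three-atom unit C7'–O–C9 bridges C8' and C8, the two carbons this ring shares with the γ-lactone ring. The ether ring is therefore the adduct of an aldehyde-derived carbonyl ylide with the C8=C8' alkene of a 5-aryl butenolide.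
3. Cuts, in order: the five O–benzyl bonds; C9–C8 and C7'–C8' together (retro-[3+2]); C8=C8' (retro-metathesis); the acrylate C9'–O bond; and C7–C8 (vinyl addition).
4. Forward order: the lactone ring is made first (Grignard addition, resolution, acryloylation, ring-closing metathesis). The tetrahydrofuran ring follows, by cycloaddition with the ylide released from a bis(silylmethyl) acetal of the catechol aldehyde. The phenols are freed last.
5. Stereochemistry: C7 (S) comes from a lipase resolution. C8 (R) and C8' (S) follow from attack on the butenolide face anti to the C7 aryl group, with an obligatory cis fusion. C7' (S) comes from exo approach of the ylide.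

Key step: step 7

Assumption: the two O-benzylated aldehydes are taken as catalogue compounds; each is otherwise one benzylation (BnBr, K2CO3, DMF) away from the parent hydroxybenzaldehyde.

Step 1
Reactants: 1 3,4,5-tribenzyloxybenzaldehyde; 2 vinylmagnesium bromide
Product: 3 (±)-1-(3,4,5-tribenzyloxyphenyl)prop-2-en-1-ol
Conditions: CH2=CHMgBr (1.2 equiv), THF, −78 to 0 °C; then sat. aq. NH4Cl
Reagents that add atoms: vinylmagnesium bromide (2), C=C[Mg]Br
Why: Grignard 1,2-addition to a non-enolisable aromatic aldehyde is reliable and forms the C7–C8 bond; C7 arises racemic here and is resolved in step 2.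

Step 2
Reactants: 3 (±)-1-(3,4,5-tribenzyloxyphenyl)prop-2-en-1-ol
Product: 4 (S)-1-(3,4,5-tribenzyloxyphenyl)prop-2-en-1-ol
Conditions: immobilised Candida antarctica lipase B (Novozym 435), vinyl acetate (3 equiv), toluene, 40 °C, stopped just past half conversion; chromatography
Reagents that add atoms: none
Why: In this lipase-catalysed acylative kinetic resolution of a 1-arylallyl alcohol, the empirical size rule for secondary alcohols predicts that the enzyme seats the vinyl group in its small pocket and acetylates the (R)-enantiomer, so the unreacted (S)-alcohol, which carries the C7 configuration of the target, should be left in high enantiopurity once conversion passes one half.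

Step 3
Reactants: 4 (S)-1-(3,4,5-tribenzyloxyphenyl)prop-2-en-1-ol; 5 acryloyl chloride
Product: 6 (S)-1-(3,4,5-tribenzyloxyphenyl)prop-2-en-1-yl acrylate
Conditions: CH2=CHCOCl (1.3 equiv), Et3N (1.5 equiv), CH2Cl2, −20 to 0 °C
Reagents that add atoms: acryloyl chloride (5), C=CC(=O)Cl
Why: O-acylation of a secondary alcohol with an acid chloride and an amine base breaks only the O–H bond, so C7 keeps its configuration, and the cold, short reaction limits ionisation of the electron-rich benzylic allylic ester.

Step 4
Reactants: 6 (S)-1-(3,4,5-tribenzyloxyphenyl)prop-2-en-1-yl acrylate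
Product: 7 (S)-5-(3,4,5-tribenzyloxyphenyl)furan-2(5H)-one
Conditions: second-generation Grubbs catalyst (H2IMes)(PCy3)Cl2Ru=CHPh (5 mol%), 1,4-benzoquinone (10 mol%), CH2Cl2 (0.01 M), reflux
Reagents that add atoms: none
Why: Ring-closing metathesis of an allyl acrylate, a standard entry to butenolides, closes the five-membered lactone ring with loss of ethene under neutral conditions that leave the acidic C7–H alone, while benzoquinone intercepts ruthenium hydrides that could move the double bond.

Step 5
Reactants: 8 3,4-dibenzyloxybenzaldehyde
Product: 9 3,4-dibenzyloxybenzaldehyde dimethyl acetal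
Conditions: HC(OMe)3 (3 equiv), TsOH·H2O (1 mol%), MeOH, rt; Et3N quench
Reagents that add atoms: trimethyl orthoformate, COC(OC)OC
Why: Acid-catalysed acetalisation with an orthoester as water scavenger is routine for electron-rich benzaldehydes and creates no stereocentre.

Step 6
Reactants: 9 3,4-dibenzyloxybenzaldehyde dimethyl acetal; 10 trimethylsilylmethanol
Product: 11 3,4-dibenzyloxybenzaldehyde bis(trimethylsilylmethyl) acetal
Conditions: Me3SiCH2OH (2.5 equiv), PPTS (5 mol%), toluene, 80 °C, MeOH–toluene azeotrope distilled off; Et3N quench
Reagents that add atoms: trimethylsilylmethanol (10), C[Si](C)(C)CO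
Why: Acid-catalysed transacetalisation driven by removal of methanol replaces both methoxy groups, and the symmetrical acetal is chosen because loss of either alkoxy group later gives the same silylmethyl oxocarbenium ion, which a mixed methyl acetal made by statistical exchange could not guarantee.

Step 7
Reactants: 7 (S)-5-(3,4,5-tribenzyloxyphenyl)furan-2(5H)-one; 11 3,4-dibenzyloxybenzaldehyde bis(trimethylsilylmethyl) acetal
Product: 14 penta-O-benzyl furofuranone (3S,3aR,6S,6aS; both aryl groups exo), via chloro ether 12 (not isolated), via carbonyl ylide 13 (not isolated)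
Conditions: 11 (2.5 equiv), AcCl (2.5 equiv), Zn(OAc)2 (1 mol%), CH2Cl2, 0 °C to rt, then volatiles off in vacuo; 7 (1 equiv), MeCN, CsF (2.2 equiv, dried, in portions), 0 °C to rt
Reagents that add atoms: none
Why: Acetyl chloride under Zn(OAc)2 catalysis swaps one of the two identical silylmethoxy groups of 11 for chloride; 12 ionises easily to the oxocarbenium ion stabilised by the dibenzyloxyphenyl ring, fluoride removes the silyl group from the carbon next to the charged oxygen, and this 1,3-elimination releases ylide 13, which is trapped at once by 7. The closest known reaction type is the fluoride-induced 1,3-elimination of α-chloroalkyl trimethylsilylmethyl ethers to non-stabilised carbonyl ylides and their [3+2] cycloaddition to acrylates, fumarates and maleates; an aryl group on the ylide and a butenolide as partner widen the scope but not the type. The tetrahydrofuran ring closes by a suprafacial [π4s+π2s] cycloaddition that forms C9–C8 and C7'–C8' (in the asynchronous limit a Michael attack of the CH2 terminus followed by 5-(enolexo)-endo-trig collapse of the lactone enolate onto the oxocarbenium carbon), so the ring fusion can only be cis. C8 and C8' are set by the C7 stereocentre, whose bulky aryl group shields one face of the flat butenolide and sends the ylide to the other, and C7' is set by exo approach of the extended (E) ylide, which keeps the catechol ring clear of the lactone carbonyl and places it on the convex face. Regiochemistry rests on polarity and size: the donor aryl ring holds the positive end of the dipole at C7', the unsubstituted CH2 carries the largest HOMO coefficient and meets the electrophilic β-carbon C8, and the smaller terminus thus ends up beside the crowded C7. Keeping 12 in excess over the sparingly soluble CsF leaves no free fluoride to remove the acidic C7–H, and a minor endo C7' epimer, if formed, is separable and can be re-equilibrated with a trace of acid through the p-benzyloxybenzyl cation.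

Step 8
Reactants: 14 penta-O-benzyl furofuranone
Product: 15 (3S,3aR,6S,6aS)-6-(3,4-dihydroxyphenyl)-3-(3,4,5-trihydroxyphenyl)tetrahydro-1H,3H-furo[3,4-c]furan-1-one (CNP0290035.1)
Conditions: BCl3 (1 M in CH2Cl2, 10 equiv), C6HMe5 (15 equiv), CH2Cl2, −78 °C, argon; then H2O–THF, −78 °C to rt
Reagents that add atoms: none
Why: Lewis-acid debenzylation of aryl benzyl ethers with pentamethylbenzene as non-basic cation scavenger (Friedel–Crafts capture of the benzyl cation) works at −78 °C without hydrogen, so the benzylic C7–O and C7'–O bonds that hydrogenolysis would endanger and all four stereocentres should stay intact.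

**Compound list**

1 | 3,4,5-tribenzyloxybenzaldehyde | O=Cc1cc(OCc2ccccc2)c(OCc2ccccc2)c(OCc2ccccc2)c1 | starting material
2 | vinylmagnesium bromide | C=C[Mg]Br | starting material
3 | (±)-1-(3,4,5-tribenzyloxyphenyl)prop-2-en-1-ol | OC(C=C)c1cc(OCc2ccccc2)c(OCc2ccccc2)c(OCc2ccccc2)c1 | intermediate
4 | (S)-1-(3,4,5-tribenzyloxyphenyl)prop-2-en-1-ol | O[C@H](c1cc(OCc2ccccc2)c(OCc2ccccc2)c(OCc2ccccc2)c1)C=C | intermediate
5 | acryloyl chloride | C=CC(=O)Cl | starting material
6 | (S)-1-(3,4,5-tribenzyloxyphenyl)prop-2-en-1-yl acrylate | C=CC(=O)O[C@H](c1cc(OCc2ccccc2)c(OCc2ccccc2)c(OCc2ccccc2)c1)C=C | intermediate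
7 | (S)-5-(3,4,5-tribenzyloxyphenyl)furan-2(5H)-one | O=C1O[C@H](c2cc(OCc3ccccc3)c(OCc3ccccc3)c(OCc3ccccc3)c2)C=C1 | intermediate
8 | 3,4-dibenzyloxybenzaldehyde | O=Cc1ccc(OCc2ccccc2)c(OCc2ccccc2)c1 | starting material
9 | 3,4-dibenzyloxybenzaldehyde dimethyl acetal | COC(OC)c1ccc(OCc2ccccc2)c(OCc2ccccc2)c1 | intermediate
10 | trimethylsilylmethanol | C[Si](C)(C)CO | starting material
11 | 3,4-dibenzyloxybenzaldehyde bis(trimethylsilylmethyl) acetal | C[Si](C)(C)COC(OC[Si](C)(C)C)c1ccc(OCc2ccccc2)c(OCc2ccccc2)c1 | intermediate
12 | chloro(3,4-dibenzyloxyphenyl)methyl trimethylsilylmethyl ether (racemic, not isolated) | ClC(OC[Si](C)(C)C)c1ccc(OCc2ccccc2)c(OCc2ccccc2)c1 | intermediate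
13 | (E)-carbonyl ylide of 3,4-dibenzyloxybenzaldehyde, ArCH=O(+)–CH2(−) (not isolated) | [CH2-]/[O+]=C/c1ccc(OCc2ccccc2)c(OCc2ccccc2)c1 | intermediate
14 | (3S,3aR,6S,6aS)-6-(3,4-dibenzyloxyphenyl)-3-(3,4,5-tribenzyloxyphenyl)tetrahydro-1H,3H-furo[3,4-c]furan-1-one | O=C1O[C@H](c3cc(OCc4ccccc4)c(OCc4ccccc4)c(OCc4ccccc4)c3)[C@H]2CO[C@H](c3ccc(OCc4ccccc4)c(OCc4ccccc4)c3)[C@@H]12 | intermediate
15 | (3S,3aR,6S,6aS)-6-(3,4-dihydroxyphenyl)-3-(3,4,5-trihydroxyphenyl)tetrahydro-1H,3H-furo[3,4-c]furan-1-one | O=C1O[C@H](c2cc(O)c(O)c(O)c2)[C@H]2CO[C@H](c3ccc(O)c(O)c3)[C@@H]12 | target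

**Step count**

Total step count: 8. Longest linear sequence: 6 steps (1, 2, 3, 4, 7, 8). The ylide branch (5, 6) joins at step 7.

**Steps most likely to fail**

**Step 7.** The short-lived ylide may be lost before it meets the alkene, in three ways:
- closure to the oxirane;
- capture by traces of free aldehyde;
- proton transfer from the acidic C7–H, which would also erode enantiopurity.

Exo/endo or regiochemical control may also be poor.

The fallback makes the same two bonds one at a time through a tether. It sets out from 7 (with 9 as partner) and returns at 14.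
- Benzophenone-sensitised photoaddition of methanol to 7 (hν 350 nm, MeOH) should deliver a hydroxymethyl radical to C8 anti to the aryl group. This gives the trans-hydroxymethyl lactone F1 under neutral conditions.
- Acetal exchange of its primary alcohol with an excess of 9 (PPTS, toluene, methanol distilled off) gives the mixed methyl acetal F2.
- LiN(SiMe3)2 and Me3SiCl (THF, −78 °C) convert the lactone, which no longer has an acidic C7–H, into the silyl ketene acetal F3.
- Catalytic Me3SiOTf in CH2Cl2 at −78 °C then ionises the acetal, and C8' attacks C7' in an intramolecular Mukaiyama aldol-type reaction. The short tether allows only the cis-fused ring, and the aryl group should take the convex face, giving 14.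

**Step 8.** Coordination of BCl3 to the ring oxygens may ionise the benzylic C7'–O or C7–O bond. The cation may then be captured by the arene scavenger or reclose with epimerisation. The free pyrogallol may also oxidise in air during work-up.

The fallback is reductive instead of Lewis-acidic cleavage, from 14 straight to 15. The conditions are H2 (1 atm), Pd/C, EtOAc–THF, rt, stopped as soon as the last aryl benzyl ether has gone. It relies on primary benzyl aryl ethers being hydrogenolysed faster than the hindered secondary ring C–O bonds. No new compound arises on this path (F0).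

**Step 2.** The very large tribenzyloxyphenyl group may fit the enzyme poorly, so acylation may be slow or may discriminate little between the enantiomers. Half of the material is lost in any case.

The fallback creates C7 by asymmetric catalysis instead of resolution. It sets out from 1 and returns at 4, bypassing 3.
- Divinylzinc F4 is prepared from 2 and ZnCl2 in Et2O, with the magnesium salts precipitated by 1,4-dioxane and filtered off.
- It is added to 1 in toluene at 0 °C with (2S)-(−)-3-exo-morpholinoisoborneol (10 mol%), an amino-alcohol-catalysed organozinc addition.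
- This ligand enantiomer directs the transferred group to the Si face of aromatic aldehydes and should give the (S)-carbinol 4.
- Any shortfall in enantiopurity could be made good by recrystallising 7.

**Further compounds**

F1 | step 7 | (4R,5S)-4-(hydroxymethyl)-5-(3,4,5-tribenzyloxyphenyl)dihydrofuran-2(3H)-one | O=C1O[C@H](c2cc(OCc3ccccc3)c(OCc3ccccc3)c(OCc3ccccc3)c2)[C@@H](CO)C1
F2 | step 7 | (4R,5S)-4-{[(3,4-dibenzyloxyphenyl)(methoxy)methoxy]methyl}-5-(3,4,5-tribenzyloxyphenyl)dihydrofuran-2(3H)-one (acetal epimers) | O=C1O[C@H](c2cc(OCc3ccccc3)c(OCc3ccccc3)c(OCc3ccccc3)c2)[C@@H](COC(OC)c2ccc(OCc3ccccc3)c(OCc3ccccc3)c2)C1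
F3 | step 7 | (4R,5S)-2-trimethylsilyloxy-4,5-dihydrofuran derived from F2 (silyl ketene acetal) | C[Si](C)(C)OC1=C[C@H](COC(OC)c2ccc(OCc3ccccc3)c(OCc3ccccc3)c2)[C@@H](c2cc(OCc3ccccc3)c(OCc3ccccc3)c(OCc3ccccc3)c2)O1
F0 | step 8 | none | none
F4 | step 2 | divinylzinc | C=C[Zn]C=C
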